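No constants were on the table for this flask, so the meeting set out to read its clock from the earlier runs.

| setting | ochre | amber | blue | flask |
|---|---|---|---|---|
| starting material | 0.050 M | 0.050 M | 0.075 M | 0.050 M |
| reagent | 0.45 equiv | 1.8 equiv | 0.90 equiv | 0.900 equiv |
| remark | run made earlier | run made earlier | run made earlier |  |
| time |  |  |  | 6.0 h |

| run | time / h | starting material / % | target / % | side product B / % |
|---|---|---|---|---|
| ochre | 1.33 | 28 | 17 | 58 |
| ochre | 2.50 | 20 | 8 | 76 |
| ochre | 4.00 | 16 | 3 | 78 |
| ochre | 5.00 | 16 | 4 | 83 |
| ochre | 6.00 | 14 | 1 | 84 |
| amber | 0.500 | 0 | 83 | 10 |
| amber | 0.833 | 2 | 88 | 9 |
| amber | 1.50 | 0 | 90 | 10 |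
| amber | 3.00 | 0 | 85 | 10 |
| amber | 6.00 | 0 | 87 | 9 |
| blue | 1.33 | 1 | 64 | 37 |
| blue | 2.50 | 0 | 63 | 33 |
| blue | 4.00 | 3 | 62 | 35 |
| blue | 5.00 | 0 | 61 | 34 |
| blue | 6.00 | 2 | 60 | 35 |

(standard deviation of a reading: 1.5 percentage points)

- in percentages every species weighs as the starting material in it: one side product B counts as two
- the reaction counts as stopped when no species that holds the starting material changes by six tenths of a point or more over the second half of the time

1. at 6.0 h, what has stopped the reaction, if anything has (it is still moving / the reagent has run out first / all of the starting material has reacted)
2. part of the starting material gone at 6.0 h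
3. the target standing at 6.0 h, as a percentage of the starting material charged
4. the side product B standing at 6.0 h, as a percentage of the starting material charged

The analyst reported that the blue run has the flask's equivalents at 0.075 M instead of 0.050 M. She argued that if each step is two species meeting, the flask follows blue's curve stretched by that ratio, so 6.0 h in the flask stands for 4.00 h in blue, where blue reads 62% target and 35% side product B. The process chemist asked which charge gives out first in the flask. She answered that, at one reagent per target and one per side product B, those blue readings use reagent equal to 79.5% of the starting material charged, under the 0.900 equiv charged to the flask, so she expected the starting material to be the limiting reagent there. I proposed counting half-lives. Blue's highest starting-material reading from 1.33 h on is 3%; taking that as an upper estimate for 1.33 h and stretching it to the flask gives a mean half-life of starting material of about 0.394 h. The flask's 6.0 h holds 15.2 of these, which leaves an estimated 0.00263% of the starting material. The meeting committed to those blue readings.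

The forecast gave all of the starting material has reacted, conversion 100%, 62% target and 35% side product B, holding that “selectivity depends on equivalents, not concentration”.

The flask gives all of the starting material has reacted, with conversion >99.9%, 63.6% target and 35.1% side product B.

    starting material + reagent → target (k = 0.0890 M⁻¹ s⁻¹)
    starting material + 2 reagent → side product A (k = 0.0610 M⁻² s⁻¹)
    starting material + target → side product B (k = 0.0120 M⁻¹ s⁻¹)

At 3.00 h the count gives 0.510% of starting material and the flask holds 0.0172%. At 0.0514 h the flask's starting material has a half-life of 0.83 h by the step with target, shorter than the 5.6 h by the step with two reagent.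

In the neighbour flask with 2.20 equiv of reagent, scaling the half-life by the reagent charge gives about 0.161 h, so 37.3 half-lives in 6.0 h. That flask ends with 0% of its starting material, 54% of its reagent and 87.4% target.

The data stem from a simulated flask on assumed constants, noise included.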